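- The constants I needed were two, both on fractions of the charge: κ for activation, so that making runs at κsb with s the starting material left and b the activator left in equivalents, and λ for the first-order using of activated form, which runs at λx.

all flasks: starting material 0.050 M
- oak: activator 0.50 equiv; capture agent 0.050 M; run made earlier
- alder: activator 0.75 equiv; capture agent 0.050 M; run made earlier
- flask: activator 1.00 equiv; capture agent 0.0500 M; time 10 h

| run | time / h | activated form / % | ring / % | starting material / % |
|---|---|---|---|---|
| oak | 1.00 | 9.6 | 0.4 | 89.6 |
| oak | 2.50 | 16.3 | 2.3 | 76.8 |
| oak | 5.00 | 18.6 | 6.9 | 65.6 |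
| oak | 12.0 | 13.3 | 18.3 | 52.5 |
| alder | 1.00 | 12.7 | 0 | 85.0 |
| alder | 2.50 | 21.7 | 3.5 | 70.2 |
| alder | 5.00 | 26.9 | 11.2 | 51.8 |
| alder | 12.0 | 17.9 | 23.3 | 33.3 |

(readings scatter by 1 percentage point)

* time up to 10 h at which activated form stands highest
* the amount of activated form, in percent of the starting material charged, at that time

- percentages count the starting material that a species holds: one open dimer counts as two
- what may be going on: starting material + activator -> activated form; activated form -> ring; starting material + activated form -> open dimer; capture agent + activated form -> trapped intermediate

- Oak's first reading, through the integrated second-order law, gave κ = 0.247 h⁻¹.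
- The flask is charged with 1.00 equiv, so I set b equal to s, and s falls as one over one plus κt.
- At a peak making meets using. Alder's reading at 5.00 h, taken as its peak, gave λ = 0.127 h⁻¹, and there x was a share φ = 0.558 of the starting material lost.
- Setting φ(1−s) equal to κs²/λ gave s = 0.412, so x = 32.8% at 5.79 h.
- The weak link was λ: that subtraction charged all lost starting material to the activator, but dimer formation spends none.
- I reforged it from alder's balance at 12.0 h: ring plus 3/4 of the unread remainder, split evenly between dimer and trapped intermediate, over the area under the activated-form curve. That gave λ = 0.170 h⁻¹.
- The peak ratio κ/λ, which turns sb into the quasi-steady level of activated form, became ρ = 1.45. I committed to s = 0.457, x = 30.3% at 4.82 h.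
- The forecast, higher than mine, stood at 33% and 4.7 h, its grounds: “Production equals loss near 4.5–5 h.”
- The flask peaked at 33.5% at 4.50 h, near the forecast, with 44.4% of the starting material and 47.7% of the activator left. Put into the peak ratio, those give 30.8%.

    starting material + activator → activated form (k = 5.00 M⁻¹ h⁻¹)
    activated form → ring (k = 0.0920 h⁻¹)
    starting material + activated form → open dimer (k = 0.980 M⁻¹ h⁻¹)
    capture agent + activated form → trapped intermediate (k = 0.940 M⁻¹ h⁻¹)

- For the neighbour flask stopped at 2.5 h, s = 61.8% made ρs² = 55.6%, the level being chased, so I expected activated form still climbing. Computed, that neighbour flask held 29.9%, less than that level, and the highest it had reached by then was 29.9%.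

Readings and results stem from a simulated flask for an exercise.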